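**Strategy.** Everything rests on cutting the pyrrole ring at C3–C4, the ring C=C bond that is substituted at one end only (heneicosyl on C3, hydrogen on C4). Ring-closing metathesis makes this bond and, in the same operation, closes the five-membered N1–C2–C3–C4–C5 ring with the chain locked at C3. The precursor is an acyclic, racemic N-tosyl amino ester: C2 carries a 1,1-disubstituted alkene holding the C21 chain, and nitrogen carries an allyl group. The tosyl group keeps nitrogen off ruthenium and later leaves as sulfinate, so aromatisation needs no oxidant.

Key step: step 6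

Assumption: the target has no stereocentre, so every intermediate with an sp3 C2 is made and carried as the racemate. C2 becomes planar in the last step.

Step 1
Reactants: 1 1-bromoeicosane; 2 2,3-dibromopropene
Product: 4 2-bromotricos-1-ene, via eicosylmagnesium bromide 3 (not isolated)
Conditions: Mg, THF, 45 °C; then 2, CuI (5 mol %), THF, 0 °C → rt
Reagents that add atoms: none
Why: Copper-catalysed allylic substitution of a Grignard reagent displaces only the allylic C–Br bond of 2 (direct and allylic-shift attack give the same product), leaves the vinylic bromide as the handle for step 2, and joins C20 to the allylic CH2 to give exactly the C21 chain.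

Step 2
Reactants: 4 2-bromotricos-1-ene
Product: 7 (tricos-1-en-2-yl)boronic acid, via tricos-1-en-2-ylmagnesium bromide 5 (not isolated), via diisopropyl (tricos-1-en-2-yl)boronate 6 (not isolated)
Conditions: Mg, THF, 50 °C; added to B(OiPr)3 (2 equiv), THF, −40 °C → rt; 1 M HCl
Reagents that add atoms: triisopropyl borate, CC(C)OB(OC(C)C)OC(C)C; water, O
Why: Grignard formation from a 2-bromo-1-alkene is followed by electrophilic trapping with a borate ester, where inverse addition to excess borate prevents double alkenylation and acidic hydrolysis frees the boronic acid, a more reactive partner for step 3 than a pinacol ester.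

Step 3
Reactants: 7 (tricos-1-en-2-yl)boronic acid; 8 glyoxylic acid (used as the monohydrate); 9 allylamine
Product: 11 2-(allylamino)-3-methylenetetracosanoic acid (racemic), via 2-(allylimino)acetic acid 10 (not isolated)
Conditions: CH2Cl2–(CF3)2CHOH (9:1), rt → 40 °C
Reagents that add atoms: none
Why: In this Petasis borono-Mannich reaction the carboxylate of 10 binds boron and the alkenyl group migrates intramolecularly to the iminium carbon, forming C2–C3 in a non-basic medium that leaves the β,γ-alkene unconjugated, and C2 forms as a racemate because nothing chiral is present, which is harmless since step 8 erases it.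

Step 4
Reactants: 11 2-(allylamino)-3-methylenetetracosanoic acid
Product: 12 methyl 2-(allylamino)-3-methylenetetracosanoate (racemic)
Conditions: SOCl2, MeOH–CH2Cl2, 0 → 45 °C; NaHCO3 wash
Reagents that add atoms: methanol, CO
Why: Fischer-type esterification with HCl generated in situ is the standard method for vinylglycine-type amino acids, because the protonated amine protects itself and deactivates the neighbouring alkene towards HCl addition and migration.

Step 5
Reactants: 12 methyl 2-(allylamino)-3-methylenetetracosanoate
Product: 13 methyl 2-[allyl(tosyl)amino]-3-methylenetetracosanoate (racemic)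
Conditions: TsCl, pyridine, DMAP (10 mol %), CH2Cl2, 0 → 40 °C
Reagents that add atoms: p-toluenesulfonyl chloride, Cc1ccc(cc1)S(=O)(=O)Cl
Why: This is a DMAP-catalysed sulfonylation of a secondary amine in which pyridine is too weak a base to pull the alkene into conjugation with the ester, and prior esterification rules out mixed anhydride formation.

Step 6
Reactants: 13 methyl 2-[allyl(tosyl)amino]-3-methylenetetracosanoate
Product: 14 methyl 3-heneicosyl-1-tosyl-2,5-dihydro-1H-pyrrole-2-carboxylate (racemic)
Conditions: RuCl2(=CHPh)(PCy3)(H2IMes) (second-generation Grubbs catalyst, 5 mol %), 1,4-benzoquinone (10 mol %), CH2Cl2 (0.01 M), reflux, Ar purge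
Reagents that add atoms: none
Why: Ring-closing olefin metathesis proceeds through ruthenium alkylidenes: the benzylidene first exchanges with the monosubstituted N-allyl alkene, the alkylidene so formed adds across the chain-bearing geminal alkene to give a ruthenacyclobutane, and its fragmentation creates C3=C4 while both =CH2 termini leave as ethene. The closest known reaction type is the closure of N-sulfonyl diallylamines and N-allyl vinylglycine esters to 3-pyrrolines, trisubstituted ring alkenes included, for which the N-heterocyclic-carbene ruthenium catalyst is the usual choice. The single ring formed, N1–C2–C3=C4–C5, closes as a five-membered ring from a 1,6-diene, a mode favoured entropically and made irreversible by escape of ethene. No stereocentre is created, and the racemic C2 centre is a spectator that vanishes in step 8. The step needs cyclisation to outrun allyl homodimerisation and hydride-induced alkene migration: the geminal alkene does not self-metathesise, initiation is confined to the allyl terminus, high dilution penalises bimolecular events, the sulfonamide nitrogen cannot ligate ruthenium, and 1,4-benzoquinone intercepts ruthenium hydrides.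

Step 7
Reactants: 14 methyl 3-heneicosyl-1-tosyl-2,5-dihydro-1H-pyrrole-2-carboxylate
Product: 15 (3-heneicosyl-1-tosyl-2,5-dihydro-1H-pyrrol-2-yl)methanol (racemic)
Conditions: iBu2AlH (3 equiv), toluene, −20 → 0 °C; aq. potassium sodium tartrate
Reagents that add atoms: none
Why: Full ester-to-alcohol reduction with a non-basic aluminium hydride leaves the acidic C2–H, the N–S bond and the ring alkene alone, needs no cryogenic control that the waxy substrate would not tolerate, and gives a carbinol that cannot ionise to an azafulvene as an N–H pyrrolylmethanol would.

Step 8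
Reactants: 15 (3-heneicosyl-1-tosyl-2,5-dihydro-1H-pyrrol-2-yl)methanol
Product: 18 3-heneicosyl-1H-pyrrole-2-carbaldehyde, via 3-heneicosyl-1-tosyl-2,5-dihydro-1H-pyrrole-2-carbaldehyde 16 (not isolated), via 4-heneicosyl-2H-pyrrole-5-carbaldehyde 17 (not isolated)
Conditions: SO3·pyridine, DMSO, Et3N, CH2Cl2, 0 °C → rt; then DBU, rt
Reagents that add atoms: none
Why: Parikh–Doering oxidation runs at temperatures where the lipid stays dissolved and gives 16, whose C2–H (α to the formyl group, allylic, next to the sulfonamide) is removed by base so that p-toluenesulfinate leaves nitrogen by an E1cB elimination to give 17, and a prototropic shift from C5 to nitrogen then delivers the aromatic ring.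

**Compound list**

1 | 1-bromoeicosane | CCCCCCCCCCCCCCCCCCCCBr | starting material
2 | 2,3-dibromopropene | C=C(Br)CBr | starting material
3 | eicosylmagnesium bromide (not isolated) | CCCCCCCCCCCCCCCCCCCC[Mg]Br | intermediate
4 | 2-bromotricos-1-ene | C=C(Br)CCCCCCCCCCCCCCCCCCCCC | intermediate
5 | tricos-1-en-2-ylmagnesium bromide (not isolated) | C=C([Mg]Br)CCCCCCCCCCCCCCCCCCCCC | intermediate
6 | diisopropyl (tricos-1-en-2-yl)boronate (not isolated) | C=C(B(OC(C)C)OC(C)C)CCCCCCCCCCCCCCCCCCCCC | intermediate
7 | (tricos-1-en-2-yl)boronic acid | C=C(B(O)O)CCCCCCCCCCCCCCCCCCCCC | intermediate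
8 | glyoxylic acid (used as the monohydrate) | O=CC(=O)O | starting material
9 | allylamine | C=CCN | starting material
10 | (E)-2-(allylimino)acetic acid (not isolated) | C=CC/N=C/C(=O)O | intermediate
11 | 2-(allylamino)-3-methylenetetracosanoic acid, racemic | C=C(CCCCCCCCCCCCCCCCCCCCC)C(NCC=C)C(=O)O | intermediate
12 | methyl 2-(allylamino)-3-methylenetetracosanoate, racemic | C=C(CCCCCCCCCCCCCCCCCCCCC)C(NCC=C)C(=O)OC | intermediate
13 | methyl 2-[allyl(tosyl)amino]-3-methylenetetracosanoate, racemic | C=C(CCCCCCCCCCCCCCCCCCCCC)C(N(CC=C)S(=O)(=O)c1ccc(C)cc1)C(=O)OC | intermediate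
14 | methyl 3-heneicosyl-1-tosyl-2,5-dihydro-1H-pyrrole-2-carboxylate, racemic | CCCCCCCCCCCCCCCCCCCCCC1=CCN(S(=O)(=O)c2ccc(C)cc2)C1C(=O)OC | intermediate
15 | (3-heneicosyl-1-tosyl-2,5-dihydro-1H-pyrrol-2-yl)methanol, racemic | CCCCCCCCCCCCCCCCCCCCCC1=CCN(S(=O)(=O)c2ccc(C)cc2)C1CO | intermediate
16 | 3-heneicosyl-1-tosyl-2,5-dihydro-1H-pyrrole-2-carbaldehyde, racemic (not isolated) | CCCCCCCCCCCCCCCCCCCCCC1=CCN(S(=O)(=O)c2ccc(C)cc2)C1C=O | intermediate
17 | 4-heneicosyl-2H-pyrrole-5-carbaldehyde (not isolated) | CCCCCCCCCCCCCCCCCCCCCC1=CCN=C1C=O | intermediate
18 | 3-heneicosyl-1H-pyrrole-2-carbaldehyde (no stereocentre) | CCCCCCCCCCCCCCCCCCCCCc1cc[nH]c1C=O | target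

Total step count: 8. Longest linear sequence: 8 steps (from 1).

**Steps most likely to fail**

Step 6. The alkylidene formed at the allyl terminus may engage the geminal alkene, which is flanked by the branched C2, too slowly. Allyl homodimerisation, or hydride-induced migration of the N-allyl double bond to an enamide, would then take over.

The fallback gives up the diene and builds the ring by a formal [3+2] isocyanide–alkyne cycloaddition. It sets out from 4 and comes back at 18.
- Dehydrobromination of 4 with excess NaNH2 in THF–liquid NH3, where the terminal acetylide is the thermodynamic sink, should give tricos-1-yne F1.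
- Ag2CO3-catalysed cycloaddition of F1 with ethyl isocyanoacetate in 1,4-dioxane at 80 °C should give ethyl 3-heneicosyl-1H-pyrrole-2-carboxylate F2. The substituted alkyne carbon bonds to the α-carbon of the isocyanoacetate, which places the chain at C3.
- LiAlH4 in THF at 0 °C should give (3-heneicosyl-1H-pyrrol-2-yl)methanol F3, which is oxidised at once with activated MnO2 in CH2Cl2 to 18.

Step 3. Transfer of the α-branched alkenyl group from boron may be sluggish. Protodeboronation of 7, or a second Mannich reaction on the secondary amine product, could then compete.

The fallback forms C2–C3 by organomagnesium addition to a preformed N-sulfonyl imine, so the tosyl group and the ester are already in place. It sets out from 4 and comes back at 13.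
- Reagent 5, made from 4 as in step 2, is added in THF at −60 °C to methyl (E)-2-(tosylimino)acetate F4. F4 is prepared from methyl glyoxylate and p-toluenesulfonyl isocyanate in hot toluene.
- 1,2-Addition to the strongly activated C=N bond should give methyl 3-methylene-2-(tosylamino)tetracosanoate F5.
- A Mitsunobu N-allylation (allyl alcohol, PPh3, DIAD, THF) needs no base, so it does not move the alkene, and it returns to 13.

Step 8. Several processes could erode the one-pot sequence:
- methylthiomethyl ether formation at the hindered carbinol
- decomposition of the sensitive α-sulfonamido aldehyde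
- incomplete sulfinate loss
- re-addition of sulfinate to the azadiene

The fallback reverses the order and aromatises before the oxidation level is adjusted. It sets out from 14 and comes back at 18.
- KOtBu in THF at 0 °C should eliminate sulfinate from 14 and give methyl 3-heneicosyl-1H-pyrrole-2-carboxylate F6.
- LiAlH4 in THF at 0 °C should give (3-heneicosyl-1H-pyrrol-2-yl)methanol F3, which is used crude.
- Activated MnO2 in CH2Cl2 should oxidise this pyrrole-activated carbinol to 18.

Further compounds
F1 | step 6 | tricos-1-yne | CCCCCCCCCCCCCCCCCCCCCC#C
F2 | step 6 | ethyl 3-heneicosyl-1H-pyrrole-2-carboxylate | CCCCCCCCCCCCCCCCCCCCCc1cc[nH]c1C(=O)OCC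
F3 | step 6 | (3-heneicosyl-1H-pyrrol-2-yl)methanol | CCCCCCCCCCCCCCCCCCCCCc1cc[nH]c1CO
F4 | step 3 | methyl (E)-2-(tosylimino)acetate | COC(=O)/C=N/S(=O)(=O)c1ccc(C)cc1
F5 | step 3 | methyl 3-methylene-2-(tosylamino)tetracosanoate, racemic | C=C(CCCCCCCCCCCCCCCCCCCCC)C(NS(=O)(=O)c1ccc(C)cc1)C(=O)OC
F6 | step 8 | methyl 3-heneicosyl-1H-pyrrole-2-carboxylate | CCCCCCCCCCCCCCCCCCCCCc1cc[nH]c1C(=O)OC
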